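I decide to count sites before I read any rate: a bis adduct carries two partners on one substrate.

all flasks: substrate 0.20 M

| run | partner | remark | time |
|---|---|---|---|
| zeta | 0.14 M | run made earlier |  |
| beta | 0.47 M | run made earlier |  |
| Wednesday's | 0.200 M |  | 4.0 min |
| Friday's | 0.500 M |  | 4.0 min |
| Tuesday's | 0.600 M |  | 4.0 min |

| run | time / min | bis adduct / % | first product / % |
|---|---|---|---|
| zeta | 0.200 | 1.3 | 11.2 |
| zeta | 0.500 | 2.7 | 17.1 |
| zeta | 1.00 | 4.2 | 18.8 |
| zeta | 1.50 | 5.4 | 18.8 |
| zeta | 2.00 | 6.5 | 15.3 |
| zeta | 3.00 | 8.1 | 11.8 |
| beta | 0.250 | 7.7 | 29.0 |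
| beta | 0.333 | 10.3 | 30.7 |
| beta | 0.667 | 21.4 | 30.6 |
| beta | 1.00 | 31.9 | 24.5 |
| beta | 1.50 | 42.9 | 18.1 |
| beta | 3.00 | 62.3 | 7.7 |

(readings scatter by 0.5 percentage points)



- bis adduct at the end, in percent of the substrate charged, for each flask in turn (Wednesday's, Friday's, Tuesday's)

Turning the question round, full conversion to bis adduct takes a partner charge of 0.400 M. Wednesday's flask holds half of that, so partner is its limiting reagent. It stands at 0.500, which I call its cover s, the partner charged divided by twice the substrate charged. Friday's flask stands at 1.25 and Tuesday's at 1.50.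

As the zero of my scale I take the statistical case: partners land at random on the sites, so a filled share f of the sites puts f² of the substrate into the doubly filled form. On this scale, with all its partner placed, Wednesday's flask stands at s², or 25.0%. The zeta run has s = 0.350, so its zero is 12.3%, and it read 8.1% at 3.00 min, still rising. Wednesday's flask runs longer with a richer partner charge, so I scale its zero by the same fraction for a low estimate of 16.5% and place my own estimate between that and 25.0%. For Friday's and Tuesday's flasks I take beta's reading of 62.3% at 3.00 min as a low mark, since both hold more partner  and run longer.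

The forecast gives 17%, 70% and 77%, and says “the mechanism is unresolved”. Its first figure lies inside my bracket.

The flasks give 19.6%, 72.8% and 81.0%, so the forecast held.

    substrate + partner → other mono adduct (k = 0.0890 L mol⁻¹ s⁻¹)
    partner + first product → over-reaction product (k = 0.00960 L mol⁻¹ s⁻¹)
    partner + first product → bis adduct (k = 0.0250 L mol⁻¹ s⁻¹)
    partner + other mono adduct → bis adduct (k = 0.0460 L mol⁻¹ s⁻¹)
    substrate + partner ⇌ first product (K = 9.90 L mol⁻¹, k = 0.100 L mol⁻¹ s⁻¹)

Bis adduct and over-reaction product both carry two partners. Wednesday's flask has 9.3% of its partner left at 4.00 min, so f is 0.453 and f² is 20.5%, beside 19.6% of bis adduct and 2.01% of over-reaction product. Friday's flask has 28% left, so f is 0.895 and f² is 80.1%, beside 72.8% and 8.34%. In Friday's flask the second partner arrives mainly through the other mono adduct: without that path, bis adduct falls from 72.8% to 24.2%.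

The numbers in the tables come from a simulation on assumed constants; scatter was added.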